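| flask | starting material | coupling partner | remark | time |
|---|---|---|---|---|
| red | 0.24 M | 4 equiv | run made earlier |  |
| ochre | 0.24 M | 2 equiv | run made earlier |  |
| midnight | 0.24 M | 4.00 equiv | one stirred flow tank at steady state, fed with the mixture as stated, mean residence time 80 min |  |
| dawn | 0.24 M (fed, over 64.0 min) | 4.00 equiv | all but starting material at the start; starting material goes in evenly over 64.0 min, the run ends at 80 min | 80 min |
| dusk | 0.24 M | 4.00 equiv | a tube with plug flow, the mixed feed as stated, residence time 80 min | 80 min |
| summer | 0.24 M | 4.00 equiv | everything together in a closed stirred flask, run for 80 min | 80 min |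

| run | time / min | target / % | side product / % |
|---|---|---|---|
| red | 5.00 | 0.9 | 0.2 |
| red | 15.0 | 2.9 | 0.8 |
| red | 30.0 | 6.2 | 1.6 |
| red | 40.0 | 7.6 | 2.0 |
| red | 60.0 | 9.4 | 4.5 |
| red | 80.0 | 11.2 | 5.4 |
| ochre | 0.667 | 0 | 0.1 |
| ochre | 1.00 | 0.6 | 0 |
| ochre | 2.00 | 0.5 | 0.6 |
| ochre | 3.00 | 0.2 | 0 |
| ochre | 5.00 | 0.9 | 0.9 |
| ochre | 8.00 | 0.5 | 0 |

(readings scatter by 0.5 percentage points)

- the stated concentrations are those of everything mixed, before any reaction; amounts are the same in each set-up
- the feed brings no volume worth counting
- the earlier runs were made in a closed, stirred flask

- the set-up with the highest share of target in all that became target or side product, at the outlet or at the end ("none" if the first two lie within 2 percentage points) (midnight / dawn / dusk / summer / none)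
- share of target in all that became target or side product, at the outlet or at the end, midnight
- share of target in all that became target or side product, at the outlet or at the end, dawn
- share of target in all that became target or side product, at the outlet or at the end, dusk
- share of target in all that became target or side product, at the outlet or at the end, summer

- The red run at 80.0 min still has 83.4 % of the charged starting material as neither target nor side product, so its share of target in what has reacted to either (the selectivity) is a reading taken partway and depends on when it is read.
- Pooled over the red readings up to 40.0 min, the share reads 79.3 %, and at 80.0 min it reads 67.5 %, lower, so in the red readings the share falls as the material ages.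
- For dawn, the mean age, 48.0 min, is the average time the starting material has spent in the flask at the end.
- One extreme of dawn has the whole charge in at the start, with age 80 min and share 67.5 %. The other has it in at the end of the feed, with age 16.0 min and a share near 79.3 %.
- The real ages of dawn run evenly between these extremes, and its mean age stands half of the way along. Taking the midpoint of the two red shares as the share at that mean age, my reckoning for dawn is 73.4 %.
- Dusk and summer hold material of age 80 min, so I reckon 67.5 % for each. Midnight has the same mean age as dusk, so reading the share at the mean age gives it 67.5 % as well. Dawn leads by 5.9 percentage points, beyond the margin.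
- The forecast chose dawn, with 72 % for dawn, 67.5 % for dusk and summer and 59 % for midnight, on the ground “so target is younger”.
- The simulation gives 74.1 % for dawn and 67.4 % for dusk and summer, while midnight, at equal mean age, gives 64.4 %, lower than dusk. The best set-up is dawn.

    coupling partner + intermediate A → side product (k = 0.00443 M⁻¹ min⁻¹)
    intermediate B ⇌ intermediate D (K = 1.07, k = 0.00376 min⁻¹)
    starting material → intermediate B (k = 0.00262 min⁻¹)
    intermediate B ⇌ intermediate C (K = 1.02, k = 0.197 min⁻¹)
    starting material ⇌ dormant form (K = 0.590, k = 0.0128 min⁻¹)
    starting material + coupling partner → target (k = 0.00289 M⁻¹ min⁻¹)
    starting material ⇌ intermediate A (K = 0.900, k = 0.00999 min⁻¹)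

- Dusk read at 50 min, close to dawn's mean age of 48.0 min, gives 74.6 % beside dawn's 74.1 %. Dusk has not come to rest at 80 min, with 31 % of the starting material still unbound. At ten times the time, dawn's mean age of 768 min is nearly all of dusk's 800 min, and the shares stand at 50.5 % for dawn and 50.4 % for dusk. Dusk then holds 2.77 % starting material, 31.0 % target and 30.5 % side product.

Readings and results were computed for substances that don't exist; noise was put on by code.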